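**Retrosynthetic overview**

1. Only one ring is made, the 1,4-dioxane, and it is made last. Both benzene rings are bought: eugenol 1 is demethylated to 4-allylcatechol 2, and 3,4,5-trimethoxybenzaldehyde 3 is olefinated to (Z)-isoelemicin 4.
2. Key disconnection: both ring C–O bonds at once (retro oxa-[4+2]) to 4 and 4-allyl-1,2-benzoquinone 5, the two-electron oxidation product of 2. This is the oxidative union of an allylcatechol with a propenylbenzene by which plants are thought to assemble benzodioxane neolignans, taken at the quinone stage so that the propenyl unit needs no free phenol and no O-methylation follows.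
3. Regiochemistry comes from the quinone: its oxygen para to the allyl group takes the CH–CH3 carbon, the oxygen meta to it takes the CH–aryl carbon.
4. Stereochemistry: suprafacial addition turns the Z alkene into the cis ring of target 6, and a chiral Brønsted acid chooses the enantiomer.

Assumption: the SMILES is read as the cis isomer with S at the methyl-bearing carbon (on the oxygen para to the allyl group) and R at the aryl-bearing carbon (on the oxygen meta to it); which antipode of the chiral acid gives this enantiomer cannot be predicted, so the one that delivers it is identified from the first run.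

**Route**

Step 1
Reactants: 1 eugenol (4-allyl-2-methoxyphenol)
Product: 2 4-allylcatechol (4-(prop-2-enyl)benzene-1,2-diol)
Conditions: BBr3 (2.2 equiv), CH2Cl2, −78 → 0 °C, 2 h; then H2O
Reagents that add atoms: none
Why: BBr3 cleavage of an aryl methyl ether, in which boron binds the guaiacol oxygens and bromide attacks the methyl group by SN2 while the isolated terminal alkene is left alone at or below 0 °C; no stereocentre is involved.

Step 2
Reactants: 3 3,4,5-trimethoxybenzaldehyde
Product: 4 (Z)-isoelemicin [(Z)-1,2,3-trimethoxy-5-(prop-1-enyl)benzene]
Conditions: EtPPh3Br (1.3 equiv), KN(SiMe3)2 (1.25 equiv), THF, 0 °C (ylide), then 3 at −78 °C → rt; chromatography on AgNO3-impregnated silica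
Reagents that add atoms: ethyltriphenylphosphonium bromide, CC[P+](c1ccccc1)(c1ccccc1)c1ccccc1.[Br-]
Why: Wittig olefination with a non-stabilised ylide under salt-free conditions, where kinetically controlled formation of the cis-oxaphosphetane gives mainly the Z alkene (about 9:1) and the E isomer is removed on AgNO3-impregnated silica, so the geometry that later becomes the cis ring relationship is secured here.

Step 3
Reactants: 2 4-allylcatechol; 4 (Z)-isoelemicin
Product: 6 (2S,3R)-2-methyl-6-(prop-2-enyl)-3-(3,4,5-trimethoxyphenyl)-2,3-dihydro-1,4-benzodioxine, via 4-allyl-1,2-benzoquinone 5 (not isolated)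
Conditions: 2 (1.5 equiv), Ag2O (3 equiv), Na2SO4, CH2Cl2, 0 °C, 15 min, cold filtration under argon; filtrate added to 4 (1.0 equiv), 3,3'-bis(2,4,6-triisopropylphenyl)-1,1'-binaphthyl-2,2'-diyl N-triflylphosphoramide (10 mol%, using the enantiomer that gives 2S,3R), 4 Å MS, toluene–CH2Cl2, −60 °C, 24 h; Et3N quench at −60 °C
Reagents that add atoms: none
Why: Proposed new method: Ag2O dehydrogenates 2 to the o-quinone 5, which acts as an electron-poor oxa-diene (O=C–C=O) toward the electron-rich Z alkene in an inverse-electron-demand hetero-Diels–Alder reaction; the chiral acid hydrogen-bonds the more basic carbonyl oxygen (the one meta to the allyl group, whose protonated form is stabilised at the allyl-bearing ring carbon), so the nucleophilic methyl-bearing alkene carbon bonds first to the oxygen para to the allyl group and the aryl-bearing carbon then closes onto the acid-bound oxygen inside the same contact ion pair before the C–C bond can rotate, which converts the Z geometry into the cis ring and lets the chiral pocket select the alkene face, setting both stereocentres (2S,3R) at once; the closest known reaction types are the uncatalysed [4+2] additions of o-quinones to electron-rich styrenes that give 1,4-benzodioxanes and the chiral Brønsted acid-catalysed hetero-Diels–Alder reactions of o-quinone methides with styrenes.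

**Compound list**

1 | eugenol (4-allyl-2-methoxyphenol) | C=CCc1ccc(O)c(OC)c1 | starting material
2 | 4-allylcatechol (4-(prop-2-enyl)benzene-1,2-diol) | C=CCc1ccc(O)c(O)c1 | intermediate
3 | 3,4,5-trimethoxybenzaldehyde | COc1cc(C=O)cc(OC)c1OC | starting material
4 | (Z)-isoelemicin [(Z)-1,2,3-trimethoxy-5-(prop-1-enyl)benzene] | C/C=C\c1cc(OC)c(OC)c(OC)c1 | intermediate
5 | 4-allyl-1,2-benzoquinone (4-(prop-2-enyl)cyclohexa-3,5-diene-1,2-dione) | C=CCC1=CC(=O)C(=O)C=C1 | intermediate
6 | (2S,3R)-2-methyl-6-(prop-2-enyl)-3-(3,4,5-trimethoxyphenyl)-2,3-dihydro-1,4-benzodioxine (cis) | C=CCc1ccc2c(c1)O[C@H](c1cc(OC)c(OC)c(OC)c1)[C@H](C)O2 | target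

**Step count**

Total step count: 3 (steps 1 and 2 run in parallel, step 3 joins them).
Longest linear sequence: 2 steps (1 → 2 → 6, or 3 → 4 → 6).

**Steps most likely to fail**

Step 3 (highest risk). The asymmetric version is untested. The quinone may react as a carbon diene or be attacked at a ring carbon. The Z geometry may leak to the trans ring if the benzylic cation lives long enough to rotate. The regioisomer with the two oxygens exchanged may form, and the ee is unknown. The cis ring is recognised by the small vicinal coupling of the two ring CH protons (about 2–3 Hz; trans about 8 Hz).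

Fallback, setting out from 2 and coming back at 6: replace the two-electron cycloaddition by the one-electron phenol coupling and take the absolute configuration from a resolution. Compound 2 (3 equiv) is co-oxidised with commercial (E)-2,6-dimethoxy-4-(prop-1-enyl)phenol (C/C=C/c1cc(OC)c(O)c(OC)c1) using Ag2O in toluene–acetone at rt. The phenoxyl radical couples through its methyl-bearing carbon with the oxygen para to the allyl group of the semiquinone of 2. This gives the quinone methide 4-[2-(4-allyl-2-hydroxyphenoxy)propylidene]-2,6-dimethoxycyclohexa-2,5-dien-1-one F1, whose neighbouring OH closes the dioxane ring. The minor cis phenol, racemic 4-[(2R*,3S*)-3-methyl-7-(prop-2-enyl)-2,3-dihydro-1,4-benzodioxin-2-yl]-2,6-dimethoxyphenol F2, is separated from the trans isomer. It is O-methylated (MeI, K2CO3, acetone) to racemic 6 and resolved by chiral-phase SFC. The unwanted enantiomer is (2R,3S)-2-methyl-6-(prop-2-enyl)-3-(3,4,5-trimethoxyphenyl)-2,3-dihydro-1,4-benzodioxine F3.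

Step 2. The Z:E ratio is only about 9:1 and the isomers run close together; any E alkene carried on ends up as trans ring.

Fallback, setting out from 3 and coming back at 4: fix the geometry by alkyne semihydrogenation. Dibromo-olefination of 3 (CBr4, PPh3, CH2Cl2, 0 °C) gives 5-(2,2-dibromoethenyl)-1,2,3-trimethoxybenzene F4. Treatment with n-BuLi (2.1 equiv, THF, −78 °C) and then MeI gives 1,2,3-trimethoxy-5-(prop-1-ynyl)benzene F5. Hydrogenation (H2, 1 atm) over Pd on CaCO3 poisoned with Pb(OAc)2, with quinoline in hexane, gives 4 with at least 97:3 Z:E.

Step 1. HBr formed in the reaction can add to the allyl group, and the catechol is air-sensitive.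

Fallback, setting out from 1 and coming back at 5: leave out the catechol and demethylate oxidatively. NaIO4 (1.1 equiv) in H2O–AcOH at 0 °C for a few minutes converts 1 directly into 5 with loss of methanol. The quinone is extracted cold into CH2Cl2, dried over Na2SO4 and run straight into the cycloaddition of step 3 in place of the Ag2O stage. New compounds: none F0.

**Further compounds**

F1 | step 3 | 4-[2-(4-allyl-2-hydroxyphenoxy)propylidene]-2,6-dimethoxycyclohexa-2,5-dien-1-one (racemic) | C=CCc1ccc(OC(C)C=C2C=C(OC)C(=O)C(OC)=C2)c(O)c1
F2 | step 3 | 4-[(2R*,3S*)-3-methyl-7-(prop-2-enyl)-2,3-dihydro-1,4-benzodioxin-2-yl]-2,6-dimethoxyphenol (racemic cis, one enantiomer drawn) | C=CCc1ccc2c(c1)O[C@H](c1cc(OC)c(O)c(OC)c1)[C@H](C)O2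
F3 | step 3 | (2R,3S)-2-methyl-6-(prop-2-enyl)-3-(3,4,5-trimethoxyphenyl)-2,3-dihydro-1,4-benzodioxine (enantiomer of 6) | C=CCc1ccc2c(c1)O[C@@H](c1cc(OC)c(OC)c(OC)c1)[C@@H](C)O2
F4 | step 2 | 5-(2,2-dibromoethenyl)-1,2,3-trimethoxybenzene | COc1cc(C=C(Br)Br)cc(OC)c1OC
F5 | step 2 | 1,2,3-trimethoxy-5-(prop-1-ynyl)benzene | CC#Cc1cc(OC)c(OC)c(OC)c1
F0 | step 1 | none | none
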